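## Strategy

- Retrosynthesis: the O–Si bond of a silyl ether on the primary alcohol is cut first. The benzene ring is then opened across C1–C2 and C3–C4 (C1 = C–OH, C3 = C–OMe, C5 = C–alkyl), which gives a 3-alkylcyclobutenone and methoxyacetylene. The cyclobutenone goes back to a terminal alkyne and dichloroketene, and the chain to an acetylide, a C3 chloro-epoxide and a C10 Grignard reagent.
- Forward order: C10 bromide + C3 epoxide → chlorohydrin → epoxide → C2 acetylide → acetate → four-membered ring on the alkyne → benzene ring (the only ring of the target) → desilylation.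
- Enabling feature: the ring carries OH, OMe and the alkyl arm on alternate carbons with three ring CH between them. This is the 3-alkoxy-5-alkylphenol pattern that a 3-substituted cyclobutenone (four ring carbons and the OH) and an alkoxyacetylene (two ring carbons and the OMe) deliver, with the two oxygens already different. The ArCH2–CH(OAc) unit is a masked homopropargylic acetate.
- Stereochemistry: the single (R) acetoxy carbon is bought as C2 of (R)-epichlorohydrin. Every later bond is made at a flanking CH2 or at oxygen.

Key step: step 9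

Remark: the stereocentre of the target is read as (R) (OAc > ArCH2 > chain CH2 > H); TBDPS = tert-butyldiphenylsilyl.

## Route

Step 1
Reactants: 1 10-bromodecan-1-ol
Product: 2 tert-butyl[(10-bromodecyl)oxy]diphenylsilane (10-bromodecyl TBDPS ether)
Conditions: TBDPSCl, imidazole, CH2Cl2, 0 °C to rt
Reagents that add atoms: tert-butyl(chloro)diphenylsilane (TBDPSCl), CC(C)(C)[Si](Cl)(c1ccccc1)c1ccccc1
Why: Silylation of a primary alcohol with a silyl chloride and imidazole is routine, and the bulky TBDPS ether should withstand the Grignard, acetylide, zinc and thermal steps that follow.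

Step 2
Reactants: 2 10-bromodecyl TBDPS ether; 3 (R)-epichlorohydrin
Product: 5 (R)-1-chloro-13-(TBDPS-oxy)tridecan-2-ol, via Grignard reagent 4 (not isolated)
Conditions: Mg (I2 cat.), THF, 45 °C; then 3, CuI (10 mol %), THF, −40 to −20 °C; aq NH4Cl
Reagents that add atoms: none
Why: Magnesium insertion into the primary C–Br bond gives the alkyl Grignard reagent, which under CuI catalysis should open the oxirane of 3 at its unsubstituted CH2 (copper-catalysed Grignard epoxide opening) faster than it displaces chloride, so C2 of 3 is carried over unchanged as the (R)-carbinol.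

Step 3
Reactants: 5 (R)-1-chloro-13-(TBDPS-oxy)tridecan-2-ol
Product: 6 (R)-2-[11-(TBDPS-oxy)undecyl]oxirane
Conditions: powdered NaOH, Et2O, rt
Reagents that add atoms: none
Why: Intramolecular Williamson etherification of the alkoxide onto the CH2Cl carbon closes the oxirane without breaking a bond to the stereocentre, which stays (R).

Step 4
Reactants: 6 (R)-2-[11-(TBDPS-oxy)undecyl]oxirane; 7 lithium acetylide–ethylenediamine complex
Product: 8 (R)-15-(TBDPS-oxy)pentadec-1-yn-4-ol
Conditions: 7, DMSO, 0 °C to rt; aq NH4Cl
Reagents that add atoms: none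
Why: In dipolar aprotic DMSO the acetylide opens the terminal epoxide by SN2 attack at the unhindered CH2 (acetylide epoxide opening), which leaves the carbinol carbon (R) and gives the homopropargylic alcohol directly as a terminal alkyne.

Step 5
Reactants: 8 (R)-15-(TBDPS-oxy)pentadec-1-yn-4-ol
Product: 9 (R)-15-(TBDPS-oxy)pentadec-1-yn-4-yl acetate
Conditions: Ac2O, pyridine, DMAP (cat.), CH2Cl2, 0 °C to rt
Reagents that add atoms: acetic anhydride, CC(=O)OC(C)=O
Why: DMAP-catalysed acylation takes place at oxygen with retention and installs the acetate of the target early, so that no free hydroxyl meets the acid chloride and the ketene of the next step.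

Step 6
Reactants: 9 (R)-15-(TBDPS-oxy)pentadec-1-yn-4-yl acetate; 10 trichloroacetyl chloride
Product: 12 (R)-1-(4,4-dichloro-3-oxocyclobut-1-en-1-yl)-13-(TBDPS-oxy)tridecan-2-yl acetate, via dichloroketene 11 (not isolated)
Conditions: Zn–Cu couple, Et2O/DME, 10 added over 3 h, rt to reflux
Reagents that add atoms: none
Why: Zinc dechlorination of 10 releases dichloroketene, which should add [2+2] to the terminal alkyne with its carbonyl carbon on the terminal CH and CCl2 on the substituted carbon while DME ties up ZnCl2; a 1,3-chlorine shift to the 2,4-dichloro isomer would be harmless because both isomers converge in step 7.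

Step 7
Reactants: 12 (R)-1-(4,4-dichloro-3-oxocyclobut-1-en-1-yl)-13-(TBDPS-oxy)tridecan-2-yl acetate
Product: 13 (R)-1-(3-oxocyclobut-1-en-1-yl)-13-(TBDPS-oxy)tridecan-2-yl acetate
Conditions: Zn dust, AcOH, TMEDA, EtOH, 0 °C to rt
Reagents that add atoms: none
Why: Zinc in TMEDA-buffered acetic acid removes both α-chlorines by reductive dehalogenation without reducing the strained enone, and the near-neutral medium should spare the acetate and avoid elimination across the CH2–CH(OAc) unit.

Step 8
Reactants: 14 chloroacetaldehyde dimethyl acetal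
Product: 16 methoxyacetylene, via sodium methoxyacetylide 15 (not isolated)
Conditions: NaNH2 (3 equiv), liq. NH3, −33 °C; then cold brine, −70 °C; distilled into a −78 °C trap and kept as a cold toluene solution
Reagents that add atoms: none
Why: Sodium amide removes methanol and then HCl from the chloroacetal (double β-elimination) and deprotonates the alkyne formed, so cold aqueous protonation of the sodium acetylide should release the low-boiling ynol ether, which is distilled out and used at once.

Step 9
Reactants: 13 (R)-1-(3-oxocyclobut-1-en-1-yl)-13-(TBDPS-oxy)tridecan-2-yl acetate; 16 methoxyacetylene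
Product: 21 (R)-1-(3-hydroxy-5-methoxyphenyl)-13-(TBDPS-oxy)tridecan-2-yl acetate, via vinylketene 17 (not isolated), via 4-vinylcyclobutenone 18 (not isolated), via dienylketene 19 (not isolated), via cyclohexadienone 20 (not isolated)
Conditions: 16 (4 equiv), toluene, sealed tube, 80 °C then 110 °C
Reagents that add atoms: none
Why: On heating, the C1–C4 σ-bond of 13 breaks in a 4π-electrocyclic opening to vinylketene 17, whose ketene C=C adds [2+2] to the electron-rich alkyne to give 18; a second 4π opening gives dienylketene 19, 6π-electrocyclisation gives cyclohexadienone 20, and enolisation gives the phenol (Danheiser benzannulation; closest precedent is 3-alkylcyclobutenones with alkoxyacetylenes, which give 5-alkylresorcinol monoethers). The transient four-membered ring closes by ketene–alkyne [2+2] cycloaddition, and the benzene ring closes by thermal disrotatory 6π-electrocyclisation between the ketene carbon (the former carbonyl carbon) and the former C4 methylene. No stereocentre is created in the product: the sp3 ring carbon of 18 is uncontrolled but is erased on ring opening, and the (R)-acetoxy carbon is insulated from the reacting π-system by a CH2 group and meets only neutral thermal conditions. The step needs regioselectivity in the [2+2], and the polarity of the ynol ether secures it: its nucleophilic unsubstituted carbon bonds to the electrophilic ketene carbonyl carbon and its methoxy-bearing carbon to the former C2, so that OMe ends meta to both the new OH and the alkyl arm. Methoxyacetylene has no β-hydrogen for a retro-ene loss of ketene, and its excess should keep the vinylketene from acylating the product phenol.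

Step 10
Reactants: 21 (R)-1-(3-hydroxy-5-methoxyphenyl)-13-(TBDPS-oxy)tridecan-2-yl acetate
Product: 22 (R)-13-hydroxy-1-(3-hydroxy-5-methoxyphenyl)tridecan-2-yl acetate (CNP0164512.1)
Conditions: HF·pyridine, pyridine/THF, 0 °C to rt
Reagents that add atoms: none
Why: Fluoride cleaves the Si–O bond (silyl ether deprotection) under weakly acidic, non-nucleophilic conditions in which the secondary acetate and the phenol are inert, so the primary alcohol should be released with the stereocentre untouched.

## Compound list

1 | 10-bromodecan-1-ol | OCCCCCCCCCCBr | starting material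
2 | tert-butyl[(10-bromodecyl)oxy]diphenylsilane | BrCCCCCCCCCCO[Si](c1ccccc1)(c1ccccc1)C(C)(C)C | intermediate
3 | (R)-epichlorohydrin, (R)-2-(chloromethyl)oxirane | ClC[C@H]1CO1 | starting material
4 | [10-(TBDPS-oxy)decyl]magnesium bromide | Br[Mg]CCCCCCCCCCO[Si](c1ccccc1)(c1ccccc1)C(C)(C)C | intermediate
5 | (R)-1-chloro-13-(TBDPS-oxy)tridecan-2-ol | ClC[C@H](O)CCCCCCCCCCCO[Si](c1ccccc1)(c1ccccc1)C(C)(C)C | intermediate
6 | (R)-2-[11-(TBDPS-oxy)undecyl]oxirane | C1[C@@H](CCCCCCCCCCCO[Si](c2ccccc2)(c2ccccc2)C(C)(C)C)O1 | intermediate
7 | lithium acetylide–ethylenediamine complex | [Li]C#C.NCCN | starting material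
8 | (R)-15-(TBDPS-oxy)pentadec-1-yn-4-ol | C#CC[C@@H](CCCCCCCCCCCO[Si](c1ccccc1)(c1ccccc1)C(C)(C)C)O | intermediate
9 | (R)-15-(TBDPS-oxy)pentadec-1-yn-4-yl acetate | C#CC[C@@H](CCCCCCCCCCCO[Si](c1ccccc1)(c1ccccc1)C(C)(C)C)OC(C)=O | intermediate
10 | trichloroacetyl chloride | ClC(Cl)(Cl)C(Cl)=O | starting material
11 | dichloroketene | O=C=C(Cl)Cl | intermediate
12 | (R)-1-(4,4-dichloro-3-oxocyclobut-1-en-1-yl)-13-(TBDPS-oxy)tridecan-2-yl acetate | O=C1C=C(C[C@@H](CCCCCCCCCCCO[Si](c2ccccc2)(c2ccccc2)C(C)(C)C)OC(C)=O)C1(Cl)Cl | intermediate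
13 | (R)-1-(3-oxocyclobut-1-en-1-yl)-13-(TBDPS-oxy)tridecan-2-yl acetate | O=C1C=C(C[C@@H](CCCCCCCCCCCO[Si](c2ccccc2)(c2ccccc2)C(C)(C)C)OC(C)=O)C1 | intermediate
14 | chloroacetaldehyde dimethyl acetal (2-chloro-1,1-dimethoxyethane) | ClCC(OC)OC | starting material
15 | sodium methoxyacetylide | [Na]C#COC | intermediate
16 | methoxyacetylene (methoxyethyne) | C#COC | intermediate
17 | vinylketene, (R)-3-methylidene-1-oxo-16-(TBDPS-oxy)hexadec-1-en-5-yl acetate | O=C=CC(=C)C[C@@H](CCCCCCCCCCCO[Si](c1ccccc1)(c1ccccc1)C(C)(C)C)OC(C)=O | intermediate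
18 | 4-vinylcyclobutenone, (4R)-2-(2-methoxy-4-oxocyclobut-2-en-1-yl)-15-(TBDPS-oxy)pentadec-1-en-4-yl acetate, both epimers at the ring sp3 carbon | COC1=CC(=O)C1C(=C)C[C@@H](CCCCCCCCCCCO[Si](c2ccccc2)(c2ccccc2)C(C)(C)C)OC(C)=O | intermediate
19 | dienylketene, (R,3E)-3-methoxy-5-methylidene-1-oxo-18-(TBDPS-oxy)octadeca-1,3-dien-7-yl acetate | O=C=C/C(OC)=C\C(=C)C[C@@H](CCCCCCCCCCCO[Si](c1ccccc1)(c1ccccc1)C(C)(C)C)OC(C)=O | intermediate
20 | cyclohexadienone, (R)-1-(3-methoxy-5-oxocyclohexa-1,3-dien-1-yl)-13-(TBDPS-oxy)tridecan-2-yl acetate | COC1=CC(=O)CC(C[C@@H](CCCCCCCCCCCO[Si](c2ccccc2)(c2ccccc2)C(C)(C)C)OC(C)=O)=C1 | intermediate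
21 | (R)-1-(3-hydroxy-5-methoxyphenyl)-13-(TBDPS-oxy)tridecan-2-yl acetate | COc1cc(O)cc(C[C@@H](CCCCCCCCCCCO[Si](c2ccccc2)(c2ccccc2)C(C)(C)C)OC(C)=O)c1 | intermediate
22 | (R)-13-hydroxy-1-(3-hydroxy-5-methoxyphenyl)tridecan-2-yl acetate (CNP0164512.1) | COc1cc(O)cc(C[C@@H](CCCCCCCCCCCO)OC(C)=O)c1 | target

## Step count and risks

Total step count: 10. Longest linear sequence: 9 steps (steps 1–7, 9 and 10, from 10-bromodecan-1-ol). Step 8 is a one-step side branch.

Steps most likely to fail:

1. Step 9.
 - What may go wrong: the newly formed phenol is acylated by vinylketene that has not yet met the alkyne, the ynol ether oligomerises on heating, and the ketene dimerises. The basic hydrolysis that would normally recover the phenol from such aryl esters cannot be used, because it would also remove the secondary acetate. A short supply of the volatile alkyne from step 8 makes all of this worse.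
 - Fallback (a preformed arene is alkylated, no ring is built): it sets out from epoxide 6 and rejoins the route at 21. Commercial 3-bromo-5-methoxyphenol is benzylated (BnBr, K2CO3, acetone) to 1-(benzyloxy)-3-bromo-5-methoxybenzene F1. Magnesium in THF converts this into [3-(benzyloxy)-5-methoxyphenyl]magnesium bromide F2, which under CuI catalysis should open 6 at its CH2 terminus to give (R)-1-[3-(benzyloxy)-5-methoxyphenyl]-13-(TBDPS-oxy)tridecan-2-ol F3 with the stereocentre untouched. Acetylation (Ac2O, pyridine, DMAP) gives (R)-1-[3-(benzyloxy)-5-methoxyphenyl]-13-(TBDPS-oxy)tridecan-2-yl acetate F4, and hydrogenolysis of the benzyl ether (H2, Pd/C, EtOAc) gives 21. This path also makes step 8 unnecessary.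

2. Step 6.
 - What may go wrong: dichloroketene polymerises faster than it adds to an unactivated monosubstituted alkyne, and zinc chloride promotes ionisation or elimination of the homopropargylic acetate.
 - Fallback (a keteniminium salt replaces the ketene, no halogens are introduced): it sets out from alkyne 9 and rejoins the route at 13. The keteniminium triflate generated from N,N-dimethylacetamide, Tf2O and 2,4,6-collidine in 1,2-dichloroethane at reflux should add [2+2] to the terminal alkyne, with the iminium carbon on the terminal CH. This gives N,N-dimethyl-3-[(R)-2-acetoxy-13-(TBDPS-oxy)tridecyl]cyclobut-2-en-1-iminium triflate F5. Mild hydrolysis with aqueous NaHCO3 gives cyclobutenone 13 directly, so compound 12 and step 7 are bypassed as well.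

3. Step 2.
 - What may go wrong: Wurtz-type homocoupling while the Grignard reagent forms, opening of the epoxide by magnesium halide, in-flask closure of the magnesium chlorohydrinate followed by a second Grignard addition, and direct displacement at the C–Cl carbon, which would lower the enantiomeric purity.
 - Fallback (the stereocentre comes from a kinetic resolution, not from the chiral pool): it sets out from bromide 2 and rejoins the route at epoxide 6. Copper-catalysed coupling of 2 with allylmagnesium bromide (Li2CuCl4 cat., THF) should give tert-butyl(tridec-12-en-1-yloxy)diphenylsilane F6. Epoxidation with mCPBA in CH2Cl2 gives racemic 2-[11-(TBDPS-oxy)undecyl]oxirane F7. Hydrolytic kinetic resolution with water (0.55 equiv) and the (R,R)-configured (salen)Co(OAc) complex of trivalent cobalt (salen = N,N′-bis(3,5-di-tert-butylsalicylidene)cyclohexane-1,2-diamine dianion) is expected to hydrolyse the (S)-epoxide to (S)-13-(TBDPS-oxy)tridecane-1,2-diol F8 and leave (R)-epoxide 6, which is separated by chromatography. Compound 5 and step 3 are bypassed.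

## Further compounds

F1 | step 9 | 1-(benzyloxy)-3-bromo-5-methoxybenzene | COc1cc(Br)cc(OCc2ccccc2)c1
F2 | step 9 | [3-(benzyloxy)-5-methoxyphenyl]magnesium bromide | COc1cc([Mg]Br)cc(OCc2ccccc2)c1
F3 | step 9 | (R)-1-[3-(benzyloxy)-5-methoxyphenyl]-13-(TBDPS-oxy)tridecan-2-ol | COc1cc(OCc2ccccc2)cc(C[C@@H](CCCCCCCCCCCO[Si](c3ccccc3)(c4ccccc4)C(C)(C)C)O)c1
F4 | step 9 | (R)-1-[3-(benzyloxy)-5-methoxyphenyl]-13-(TBDPS-oxy)tridecan-2-yl acetate | COc1cc(OCc2ccccc2)cc(C[C@@H](CCCCCCCCCCCO[Si](c3ccccc3)(c4ccccc4)C(C)(C)C)OC(C)=O)c1
F5 | step 6 | N,N-dimethyl-3-[(R)-2-acetoxy-13-(TBDPS-oxy)tridecyl]cyclobut-2-en-1-iminium triflate | C[N+](C)=C1C=C(C[C@@H](CCCCCCCCCCCO[Si](c2ccccc2)(c2ccccc2)C(C)(C)C)OC(C)=O)C1.[O-]S(=O)(=O)C(F)(F)F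
F6 | step 2 | tert-butyl(tridec-12-en-1-yloxy)diphenylsilane | C=CCCCCCCCCCCCO[Si](c1ccccc1)(c1ccccc1)C(C)(C)C
F7 | step 2 | racemic 2-[11-(TBDPS-oxy)undecyl]oxirane | C1OC1CCCCCCCCCCCO[Si](c2ccccc2)(c2ccccc2)C(C)(C)C
F8 | step 2 | (S)-13-(TBDPS-oxy)tridecane-1,2-diol | OC[C@@H](O)CCCCCCCCCCCO[Si](c1ccccc1)(c1ccccc1)C(C)(C)C
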